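Everything rests on opening ring C of the genkwanin half, a 2,3-diaryl-4-pyranone, at C2–C3 and O1–C2. Its C3, the atom bonded to luteolin C6, is traced back to the CH2 of a benzyl aryl ketone, acidified by the ketone and by luteolin ring A. In one operation a 4-oxygenated benzoyl group is loaded onto the only free phenol, migrates to that CH2 (Baker–Venkataraman shift), and the released phenoxide closes ring C with loss of water. The precursor is a 2-hydroxy-4-methoxy-6-(methoxymethoxy)phenyl ketone whose CH2 already carries C6 of tetra-O-MOM-luteolin. The crowded interflavone bond is thus made earlier, at an sp3 carbon, by ketone α-arylation.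

Key step: step 10

Assumption: the C3–C6 axis between the two flavone units has no descriptor in the target structure. It is treated as configurationally undefined, and the target has no stereocentre.

Design remarks:
- **Iodination order.** Luteolin is iodinated while its 5-OH is still free. The 5-hydroxy-7-alkoxy pattern steers the electrophile to C6, whereas fully etherified 5,7-dialkoxyflavones tend to react at C8.
- **Groups next to the iodide.** The two oxygens beside the iodide carry MOM rather than benzyl, so the arylpalladium intermediate has no neighbouring phenyl ring for intramolecular C–H arylation.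
- **Temporary benzyl ether.** The phenol that becomes O1 is carried as a benzyl ether, the only group that is removed without acid. Acid at the ketone stage would unmask luteolin O5 and O7, which would close onto the ketone to give a benzofuran.
- **Base-only ring closure.** For the same reason ring C is closed under base alone.
- **Acid chloride.** The acetal-bearing acid chloride is made with a chloroenamine, which releases no HCl.
- **Bought ketone.** The 4-O-methylated phloracetophenone is purchased, which avoids a selective methylation.

Step 1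
Reactants: 1 luteolin
Product: 2 7,3',4'-tris-O-(methoxymethyl)luteolin (5-OH free)
Conditions: MOMCl (3.3 equiv), K2CO3, acetone, 0 °C → rt, N2
Reagents that add atoms: chloromethyl methyl ether (MOMCl), COCCl
Why: Williamson-type O-alkylation caps the 7-, 3'- and 4'-phenols under mild carbonate conditions, while the 5-OH, held in a hydrogen bond to the C4 carbonyl, is much less nucleophilic and stays free.

Step 2
Reactants: 2 7,3',4'-tris-O-(methoxymethyl)luteolin
Product: 3 6-iodo-7,3',4'-tris-O-(methoxymethyl)luteolin (5-OH free)
Conditions: BnNMe3 ICl2 (1.05 equiv), CaCO3, CH2Cl2–MeOH, rt, dark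
Reagents that add atoms: benzyltrimethylammonium dichloroiodate, C[N+](C)(C)Cc1ccccc1.Cl[I-]Cl
Why: In this electrophilic aromatic iodination the reagent attacks phenols but not aryl ethers in this medium, so ring B is spared, 5-hydroxy-7-alkoxyflavones are known to react at C6 next to the free 5-OH, and CaCO3 absorbs the HCl so the MOM ethers survive.

Step 3
Reactants: 3 6-iodo-7,3',4'-tris-O-(methoxymethyl)luteolin
Product: 4 6-iodo-5,7,3',4'-tetrakis-O-(methoxymethyl)luteolin
Conditions: NaH, MOMCl, DMF, 0 °C → rt
Reagents that add atoms: chloromethyl methyl ether (MOMCl), COCCl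
Why: In this Williamson-type O-alkylation, full deprotonation by NaH breaks the chelate, and the small, very reactive MOMCl reaches the phenoxide between the carbonyl and the iodine.

Step 4
Reactants: 5 2',6'-dihydroxy-4'-methoxyacetophenone
Product: 6 2'-hydroxy-4'-methoxy-6'-(methoxymethoxy)acetophenone
Conditions: MOMCl (1.05 equiv), K2CO3, acetone, 0 °C → rt
Reagents that add atoms: chloromethyl methyl ether (MOMCl), COCCl
Why: This Williamson-type mono-O-alkylation acts on two equivalent phenols, and once one is capped the other is locked in a strong hydrogen bond to the acetyl carbonyl, so one equivalent of MOMCl should stop cleanly.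

Step 5
Reactants: 6 2'-hydroxy-4'-methoxy-6'-(methoxymethoxy)acetophenone
Product: 7 2'-(benzyloxy)-4'-methoxy-6'-(methoxymethoxy)acetophenone
Conditions: BnBr, K2CO3, DMF, 60 °C
Reagents that add atoms: benzyl bromide, BrCc1ccccc1
Why: Warm K2CO3/DMF overcomes the chelation in this Williamson ether synthesis and installs the one protecting group that can later be taken off without acid.

Step 6
Reactants: 4 6-iodo-5,7,3',4'-tetrakis-O-(methoxymethyl)luteolin, 7 2'-(benzyloxy)-4'-methoxy-6'-(methoxymethoxy)acetophenone
Product: 8 1-[2-(benzyloxy)-4-methoxy-6-(methoxymethoxy)phenyl]-2-[5,7,3',4'-tetrakis-O-(methoxymethyl)luteolin-6-yl]ethanone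
Conditions: Pd2(dba)3 (2.5 mol %), XPhos (10 mol %), K3PO4 (3 equiv), 7 (1.3 equiv), toluene, 100 °C, Ar
Reagents that add atoms: none
Why: In this Buchwald–Hartwig-type ketone α-arylation, zerovalent palladium inserts into the C6–I bond, the only enolate available (from the methyl group) binds, the two ortho OMOM groups speed reductive elimination, the hindered product resists a second arylation, and the mild base K3PO4 spares the flavone.

Step 7
Reactants: 8 benzyl-protected ketone
Product: 9 1-[2-hydroxy-4-methoxy-6-(methoxymethoxy)phenyl]-2-[5,7,3',4'-tetrakis-O-(methoxymethyl)luteolin-6-yl]ethanone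
Conditions: H2 (1 atm), 10% Pd/C, EtOAc–THF, rt
Reagents that add atoms: none
Why: Catalytic hydrogenolysis cleaves the aryl benzyl ether under neutral conditions and should leave the five MOM acetals, the hindered aryl ketone and the flavone C2=C3 bond untouched at atmospheric pressure.

Step 8
Reactants: 10 4-hydroxybenzoic acid
Product: 12 4-(methoxymethoxy)benzoic acid, via methoxymethyl 4-(methoxymethoxy)benzoate 11 (not isolated)
Conditions: MOMCl (2.3 equiv), i-Pr2NEt, THF, 0 °C → rt; then 2 M NaOH, MeOH, rt; Et2O wash, cold 1 M HCl to pH 4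
Reagents that add atoms: chloromethyl methyl ether (MOMCl), COCCl; sodium hydroxide, [Na+].[OH-]
Why: Double O-alkylation of phenol and carboxylate is followed by saponification, in which hydroxide quickly cleaves the activated MOM ester while the aryl MOM ether is inert to base.

Step 9
Reactants: 12 4-(methoxymethoxy)benzoic acid
Product: 13 4-(methoxymethoxy)benzoyl chloride
Conditions: 1-chloro-N,N,2-trimethylprop-1-en-1-amine (1.1 equiv), CH2Cl2, 0 °C → rt; concentrate, use at once
Reagents that add atoms: 1-chloro-N,N,2-trimethylprop-1-en-1-amine, CC(C)=C(Cl)N(C)C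
Why: In this acid chloride formation with an α-chloroenamine, the acid adds to the keteniminium form and chloride then displaces the amide, so no HCl is released and the acid-labile aryl acetal should survive.

Step 10
Reactants: 9 1-[2-hydroxy-4-methoxy-6-(methoxymethoxy)phenyl]-2-[5,7,3',4'-tetrakis-O-(methoxymethyl)luteolin-6-yl]ethanone, 13 4-(methoxymethoxy)benzoyl chloride
Product: 16 hexakis-O-(methoxymethyl) ether of the target, via O-aroyl ester 14 (not isolated), via 2-aryl-1,3-diketone 15 (not isolated)
Conditions: 13 (1.3 equiv), pyridine, 0 °C → rt; then DBU (3 equiv), 4 Å MS, 90 °C, Ar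
Reagents that add atoms: none
Why: Acylation in pyridine can occur only at the single free phenol and gives ester 14; DBU then deprotonates the CH2, which is activated by the ketone and by luteolin ring A, and the enolate carbon attacks the neighbouring ester carbonyl through a six-membered cyclic transition state, forming C2–C3 and releasing the phenoxide of diketone 15 (Baker–Venkataraman rearrangement). The phenoxide adds to the new aroyl ketone in a 6-exo-trig closure (O1–C2), and the adduct loses water by E1cB through its acidic C3–H to give pyranone ring C. The closest known reaction type is the conversion of O-aroylated 2-hydroxydeoxybenzoins into 2,3-diarylchromones, including the one-pot DBU/pyridine variant of the rearrangement. No stereocentre is created, because the labile methine of 15 ends as sp2 C3. Intramolecular delivery secures C- over O-acylation of the enolate, the carbon can accept only one aroyl group, and the di-ortho-substituted luteolin ring twists the diketone out of a flat chelated enol, which favours closure without acid. The MOM ethers on luteolin O5 and O7 block the competing five-membered closure to a 3-aroylbenzofuran, which is why the whole sequence is kept basic.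

Step 11
Reactants: 16 hexakis-O-(methoxymethyl) ether of the target
Product: 17 CNP0200311.0
Conditions: conc. HCl (cat.), MeOH–THF, 50 °C
Reagents that add atoms: none
Why: Acid-catalysed acetal exchange with methanol removes all six MOM groups, while the C7 methyl ether and both pyranone rings are inert to dilute acid at this temperature, far below what a Wessely–Moser isomerisation needs.

Compound list
1 | luteolin (5,7,3',4'-tetrahydroxyflavone) | O=c1cc(-c2ccc(O)c(O)c2)oc2cc(O)cc(O)c12 | starting material
2 | 7,3',4'-tris-O-(methoxymethyl)luteolin, 5-OH free | O=c1cc(-c2ccc(OCOC)c(OCOC)c2)oc2cc(OCOC)cc(O)c12 | intermediate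
3 | 6-iodo-7,3',4'-tris-O-(methoxymethyl)luteolin, 5-OH free | O=c1cc(-c2ccc(OCOC)c(OCOC)c2)oc2cc(OCOC)c(I)c(O)c12 | intermediate
4 | 6-iodo-5,7,3',4'-tetrakis-O-(methoxymethyl)luteolin | O=c1cc(-c2ccc(OCOC)c(OCOC)c2)oc2cc(OCOC)c(I)c(OCOC)c12 | intermediate
5 | 2',6'-dihydroxy-4'-methoxyacetophenone | CC(=O)c1c(O)cc(OC)cc1O | starting material
6 | 2'-hydroxy-4'-methoxy-6'-(methoxymethoxy)acetophenone | CC(=O)c1c(O)cc(OC)cc1OCOC | intermediate
7 | 2'-(benzyloxy)-4'-methoxy-6'-(methoxymethoxy)acetophenone | CC(=O)c1c(OCc2ccccc2)cc(OC)cc1OCOC | intermediate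
8 | 1-[2-(benzyloxy)-4-methoxy-6-(methoxymethoxy)phenyl]-2-[5,7,3',4'-tetrakis-O-(methoxymethyl)luteolin-6-yl]ethanone | COc1cc(OCc2ccccc2)c(C(=O)Cc2c(OCOC)cc3oc(-c4ccc(OCOC)c(OCOC)c4)cc(=O)c3c2OCOC)c(OCOC)c1 | intermediate
9 | 1-[2-hydroxy-4-methoxy-6-(methoxymethoxy)phenyl]-2-[5,7,3',4'-tetrakis-O-(methoxymethyl)luteolin-6-yl]ethanone | COc1cc(O)c(C(=O)Cc2c(OCOC)cc3oc(-c4ccc(OCOC)c(OCOC)c4)cc(=O)c3c2OCOC)c(OCOC)c1 | intermediate
10 | 4-hydroxybenzoic acid | O=C(O)c1ccc(O)cc1 | starting material
11 | methoxymethyl 4-(methoxymethoxy)benzoate | COCOC(=O)c1ccc(OCOC)cc1 | intermediate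
12 | 4-(methoxymethoxy)benzoic acid | COCOc1ccc(C(=O)O)cc1 | intermediate
13 | 4-(methoxymethoxy)benzoyl chloride | COCOc1ccc(C(=O)Cl)cc1 | intermediate
14 | 3-methoxy-5-(methoxymethoxy)-2-{[5,7,3',4'-tetrakis-O-(methoxymethyl)luteolin-6-yl]acetyl}phenyl 4-(methoxymethoxy)benzoate | COc1cc(OC(=O)c2ccc(OCOC)cc2)c(C(=O)Cc2c(OCOC)cc3oc(-c4ccc(OCOC)c(OCOC)c4)cc(=O)c3c2OCOC)c(OCOC)c1 | intermediate
15 | 1-[2-hydroxy-4-methoxy-6-(methoxymethoxy)phenyl]-3-[4-(methoxymethoxy)phenyl]-2-[5,7,3',4'-tetrakis-O-(methoxymethyl)luteolin-6-yl]propane-1,3-dione (epimerisable methine, no defined configuration) | COc1cc(O)c(C(=O)C(C(=O)c2ccc(OCOC)cc2)c2c(OCOC)cc3oc(-c4ccc(OCOC)c(OCOC)c4)cc(=O)c3c2OCOC)c(OCOC)c1 | intermediate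
16 | 7-methoxy-5-(methoxymethoxy)-2-[4-(methoxymethoxy)phenyl]-3-[5,7,3',4'-tetrakis-O-(methoxymethyl)luteolin-6-yl]-4H-chromen-4-one | COc1cc(OCOC)c2c(=O)c(-c3c(OCOC)cc4oc(-c5ccc(OCOC)c(OCOC)c5)cc(=O)c4c3OCOC)c(-c3ccc(OCOC)cc3)oc2c1 | intermediate
17 | 3-[2-(3,4-dihydroxyphenyl)-5,7-dihydroxy-4-oxo-4H-chromen-6-yl]-5-hydroxy-2-(4-hydroxyphenyl)-7-methoxy-4H-chromen-4-one | COc1cc(O)c2c(=O)c(-c3c(O)cc4oc(-c5ccc(O)c(O)c5)cc(=O)c4c3O)c(-c3ccc(O)cc3)oc2c1 | target

Total step count: 11.
Longest linear sequence: 7 (steps 1, 2, 3, 6, 7, 10, 11).

Steps most likely to fail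

**Step 10.**
- Risk: the acyl shift must build a carbon flanked by three bulky aryl or aroyl groups. Ester cleavage by adventitious water, retro-Claisen loss of the aroyl group, or a stalled dehydration could outrun product formation.
- Fallback (sets out from 9, returns at 16): ring C would be closed first with a small one-carbon unit, and the 2-aryl group added afterwards. Heating 9 with N,N-dimethylformamide dimethyl acetal in toluene at 100 °C is the standard isoflavone closure of 2-hydroxydeoxybenzoins. It should give 7-methoxy-5-(methoxymethoxy)-3-[5,7,3',4'-tetrakis-O-(methoxymethyl)luteolin-6-yl]-4H-chromen-4-one F1. Commercial 1-bromo-4-(methoxymethoxy)benzene and Mg in THF give 4-(methoxymethoxy)phenylmagnesium bromide F2. With catalytic CuBr·SMe2 at −40 °C this should add 1,4 to the unsubstituted C2 of F1, in preference to the fully substituted C2 of the luteolin unit. The product is the racemic trans-2,3-diarylchroman-4-one F3. DDQ in dioxane at 90 °C would then dehydrogenate C2–C3, erasing both transient stereocentres, to give 16.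

**Step 6.**
- Risk: transfer of the enolate to an arylpalladium centre shielded by two ortho OMOM groups may be slow. Hydrodeiodination, catalyst decay or base-induced self-condensation of the ketone could then dominate.
- Fallback (sets out from 7 and 4, returns at 8): the base-generated enolate is replaced by a preformed neutral enol derivative. LiHMDS and TMSCl in THF at −78 °C convert 7 into {1-[2-(benzyloxy)-4-methoxy-6-(methoxymethoxy)phenyl]ethenyloxy}trimethylsilane F4. This is coupled with 4 through its tin enolate (Bu3SnF, Pd2(dba)3, P(t-Bu)3, toluene, 85 °C), so neither the flavone nor the acidic product meets a Brønsted base.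

**Step 9.**
- Risk: traces of HCl could cleave the acetal, or the acid chloride could hydrolyse during concentration and transfer.
- Fallback (sets out from 12 and 9, returns at 14 and from there at 16): the acid chloride is avoided altogether. A Steglich esterification of 12 with phenol 9 (EDC, DMAP, CH2Cl2, rt) gives ester 14, now isolated. It is then submitted to the DBU/pyridine stage of step 10.

Further compounds
F1 | step 10 | 7-methoxy-5-(methoxymethoxy)-3-[5,7,3',4'-tetrakis-O-(methoxymethyl)luteolin-6-yl]-4H-chromen-4-one | COc1cc(OCOC)c2c(=O)c(-c3c(OCOC)cc4oc(-c5ccc(OCOC)c(OCOC)c5)cc(=O)c4c3OCOC)coc2c1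
F2 | step 10 | 4-(methoxymethoxy)phenylmagnesium bromide | COCOc1ccc([Mg]Br)cc1
F3 | step 10 | (±)-trans-7-methoxy-5-(methoxymethoxy)-2-[4-(methoxymethoxy)phenyl]-3-[5,7,3',4'-tetrakis-O-(methoxymethyl)luteolin-6-yl]chroman-4-one (one enantiomer drawn) | COc1cc(OCOC)c2C(=O)[C@@H](c3c(OCOC)cc4oc(-c5ccc(OCOC)c(OCOC)c5)cc(=O)c4c3OCOC)[C@H](c3ccc(OCOC)cc3)Oc2c1
F4 | step 6 | {1-[2-(benzyloxy)-4-methoxy-6-(methoxymethoxy)phenyl]ethenyloxy}trimethylsilane | C=C(O[Si](C)(C)C)c1c(OCc2ccccc2)cc(OC)cc1OCOC
F0 | step 9 | none | none
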